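A small charge of incoming ligand, 0.29 M on 0.50 M of starting complex, gave 36 % of the complex with one exchanged at 4.00 h on Wednesday, its highest reading; Saturday's 1.5 M reached 68 %, then stood at 62 % at 4.00 h.

in all of them: starting complex 0.50 M

| charge | incoming ligand | remark | time |
|---|---|---|---|
| Wednesday's | 0.29 M | run made earlier |  |
| Saturday's | 1.5 M | run made earlier |  |
| ochre | 0.400 M |  | 4.0 h |
| amber | 0.500 M |  | 4.0 h |
| violet | 0.800 M |  | 4.0 h |
| grey | 1.20 M |  | 4.0 h |
| teal | 2.00 M |  | 4.0 h |

| Wednesday's: time / h | Wednesday's: complex with one exchanged / % | Saturday's: time / h | Saturday's: complex with one exchanged / % |
|---|---|---|---|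
| 0.833 | 17 | 0.833 | 62 |
| 1.50 | 28 | 1.50 | 68 |
| 2.50 | 32 | 2.50 | 68 |
| 3.00 | 34 | 3.00 | 68 |
| 4.00 | 36 | 4.00 | 62 |

(standard deviation of a reading: 1.5 percentage points)

- the numbers in the tables scatter with a standard deviation of 1.5 percentage points
- steps thought possible: incoming ligand -> decomposed reagent; starting complex + incoming ligand <-> leaving ligand + complex with one exchanged; complex with one exchanged + incoming ligand <-> leaving ligand + complex with two exchanged
- "hardly changes" means that all values lie within two and a half points (for a concentration: within two and a half percent of the largest)

* amount of complex with one exchanged at the end, in percent of the starting complex charged for ochre, amber, violet, grey, teal, in this order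
* the course of these numbers from the first flask to the last (falls, then rises / hardly changes / falls all the way / rises, then falls / rises all the way)

**Every flask differs in ligand and in ligand lost. What can they share?** The path. Let m and a be the fractions of the charged complex present as starting complex and as complex with one exchanged. Both forward steps use the same ligand, so dividing one forward rate by the other removes ligand and time; with s the ratio of the second forward rate constant to the first, da/dm = −1 + s·a/m. Integrated, this gives a = (m^s − m)/(1 − s).

**How large is s?** Let me first get it from the readings.

**How?** At the top of this curve, a = s^(s/(1 − s)), and m = s^(1/(1 − s)). Saturday's top reading is 68 %. I start from 0.160 and stop after two rounds of repeated substitution: 0.177, then 0.183. So s, the second exchange's forward rate constant over the first's, is a selectivity factor, read with the scatter of that reading.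

**Doesn't the ligand's decomposition spoil it?** Not for the forward steps: it lowers both forward rates by the same factor, so on those steps a flask moves along the curve more slowly without the curve moving.

**And the weak spot?** The back steps are left out, so I trust the curve least far along it.

**Your commitment?** The top of the curve lies at m = 12.5 %. Saturday's readings drop from 68 % to 62 % at the last, which I read as that flask having passed the top, and teal is charged with more ligand than Saturday's flask, so I expect teal past the top too, while ochre should lie on the rising side. The row should rise, then fall.

The forecast gave 44 %, 51 %, 63 %, 67 % and 53 %, rises, then falls, saying that teal “has passed the maximum”.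

The flasks give 44.6 %, 50.8 %, 61.5 %, 65.0 % and 60.5 %, so the course is: rises, then falls.

    incoming ligand → decomposed reagent (k = 0.105 /h)
    starting complex + incoming ligand ⇌ leaving ligand + complex with one exchanged (K = 3.60, k = 1.16 /M/h)
    complex with one exchanged + incoming ligand ⇌ leaving ligand + complex with two exchanged (K = 0.370, k = 0.161 /M/h)

Ochre ends with 52.8 % of its starting complex, and at that m the curve with s = 0.183 reads 44.3 %, against the flask's 44.6 %. Teal ends with 10.5 % of its starting complex, where the curve reads 68.2 %, which is 7.7 percentage points above the flask's 60.5 %, and the complex with two exchanged stands there at 29.0 %.

(The runs were computed on assumed constants.)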